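Do not trust a selectivity read from the first points of a run: the first north readings, 3.9 % of target and 3.7 % of isomer of the product A, each carry a scatter of 0.5 percentage points.

| flask | substrate | coupling partner | other conformer | remark | time |
|---|---|---|---|---|---|
| north | 0.50 M | 0.50 M | 0.35 M | run made earlier |  |
| north-west | 0.50 M | 0.50 M | 0.55 M | run made earlier |  |
| north-east | 0.50 M | 0.75 M | 0.25 M | run made earlier |  |
| flask | 0.50 M | 0.500 M | 0.250 M |  | 3.0 min |

- north (time / min: target / %, isomer of the product A / %): 0.250: 3.9, 3.7; 0.417: 3.7, 6.1; 0.667: 6.5, 9.6; 1.00: 7.3, 11.7; 1.50: 8.1, 15.3; 2.50: 9.6, 20.1; 4.00: 10.6, 22.9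
- north-west (time / min: target / %, isomer of the product A / %): 0.200: 2.6, 4.0; 0.500: 3.2, 9.1; 1.00: 4.6, 13.7; 1.50: 4.5, 18.1; 2.00: 5.9, 20.5; 3.00: 7.0, 23.9; 4.00: 7.3, 25.5
- north-east (time / min: target / %, isomer of the product A / %): 0.667: 9.7, 11.5; 1.33: 13.3, 16.2; 2.00: 15.4, 21.1; 3.00: 16.0, 23.3; 4.00: 18.1, 26.4

(standard deviation of a reading: 0.5 percentage points)

1. share of target in target plus isomer of the product A at 2.0 s
2. share of target in target plus isomer of the product A at 3.0 min
3. which of target and isomer of the product A there is more of at 3.0 min

- the numbers in the tables scatter by 0.5 percentage points (one standard deviation)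
- reactions considered so far: substrate <-> other conformer; substrate + coupling partner -> target; coupling partner + other conformer -> isomer of the product A; target <-> isomer of the product B

Work in fractions of the pool, the substrate and other conformer together. First ask what the start looks like. Divide target by isomer of the product A, then divide by the charge ratio, the substrate's fraction of the pool over the other conformer's. The first north and north-west readings, taken at 0.250 min and 0.200 min, give 0.726; carry that back to the start of the flask as a rough value, and expect a loose 59.2 % at 2.0 s.

Next ask what holds late. Make the same division at the last reading of each run, which gives 0.324, 0.315 and 0.343. Take their mean as the late factor, an apparent selectivity factor: 0.327.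

Then ask whether 3.0 min is already late. In the north-east run, target over isomer of the product A reads 0.687 at 3.00 min and 0.686 at 4.00 min, so treat it as late.

In the flask the charge ratio is 2.00, so the late ratio is 0.654, below one. So expect isomer of the product A to lead in the flask, with a share of target of 39.6 %.

The forecast gives 60 % and 41 %, slightly above mine, with isomer of the product A ahead, and it holds that “Mass balance shows target drains into isomer B”.

The flask gives 53.9 % at 2.0 s and 40.2 % at 3.0 min, with isomer of the product A ahead at 18.1 % against 12.2 % of target.

    substrate ⇌ other conformer (K = 0.350, k = 2.00 × 10⁻⁴ s⁻¹)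
    substrate + coupling partner → target (k = 0.00890 L mol⁻¹ s⁻¹)
    coupling partner + other conformer → isomer of the product A (k = 0.0150 L mol⁻¹ s⁻¹)
    target ⇌ isomer of the product B (K = 1.30, k = 0.0200 s⁻¹)

Target and isomer of the product B relax with a half-life of 0.326 min, short against 3.0 min. Now apply the late factor to the neighbour flask with 0.42 M of other conformer: its charge ratio of 1.19 gives a late ratio of 0.390 and a share of 28.1 %. The share of target in that neighbour flask at 3.0 min is 28.5 %.

(The readings come from a simulation on assumed constants.)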